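The synthesis cuts both bonds of the C4 carbonyl carbon: C4–C4a to ring A, and C4–C3 to the alkene carbon that already holds ring B and the enol ether carbon C2. C4 carries only its oxygen besides these two bonds, so carbon monoxide can supply it. One palladium-catalysed carbonylative Suzuki coupling joins a ring A iodide, CO and an α-aryl-β-methoxyvinylboronate to give an open β-methoxy enone. The iodide has iodine at C4a, flanked by the C5 methyl ether and the MOM-protected O1 phenol, with the C6 prenyl and C7 methoxy groups in place. Acid then closes ring C, and chelation-guided C5 demethylation finishes the route.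

Key step: step 9

Assumption: the bromination–dehydrobromination is taken to give mainly the vinyl bromide with bromine cis to methoxy (aryl trans to methoxy, the less crowded alkene), so retention in the two following steps leads to the E boronate and the Z enone; this geometry does not affect the outcome, because ring C closes by addition–elimination at C2.

Step 1
Reactants: 1 3,5-dimethoxyphenol
Product: 2 (3,5-dimethoxyphenoxy)triisopropylsilane
Conditions: TIPSCl, imidazole, DMF, rt
Reagents that add atoms: triisopropylsilyl chloride, CC(C)[Si](Cl)(C(C)C)C(C)C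
Why: Imidazole-promoted O-silylation of a phenol is routine, and the bulky, weakly coordinating silyl ether shields both ring positions beside it, which prepares the regiocontrol of step 2.

Step 2
Reactants: 2 (3,5-dimethoxyphenoxy)triisopropylsilane; 3 1-bromo-3-methylbut-2-ene (prenyl bromide)
Product: 5 [3,5-dimethoxy-4-(3-methylbut-2-enyl)phenoxy]triisopropylsilane, via aryllithium 4 (not isolated)
Conditions: n-BuLi, THF, 0 °C to rt; then 3, −78 °C to rt
Reagents that add atoms: none
Why: Directed ortho-metalation occurs at the ring carbon between the two methoxy groups, the only site with two unhindered coordinating neighbours, and the aryllithium then displaces the primary allylic bromide in an SN2 alkylation.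

Step 3
Reactants: 5 [3,5-dimethoxy-4-(3-methylbut-2-enyl)phenoxy]triisopropylsilane
Product: 7 1,3-dimethoxy-5-(methoxymethoxy)-2-(3-methylbut-2-enyl)benzene, via ammonium phenoxide 6 (not isolated)
Conditions: TBAF (1 M in THF, predried over molecular sieves), THF, 0 °C; then MOMCl, 0 °C to rt
Reagents that add atoms: chloromethyl methyl ether, COCCl
Why: Fluoride-induced desilylation gives a reactive ammonium phenoxide that the hard chloromethyl ether O-alkylates at once (Williamson-type etherification), so the change of protecting group costs a single operation.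

Step 4
Reactants: 7 1,3-dimethoxy-5-(methoxymethoxy)-2-(3-methylbut-2-enyl)benzene
Product: 9 1-iodo-2,4-dimethoxy-6-(methoxymethoxy)-3-(3-methylbut-2-enyl)benzene, via aryllithium 8 (not isolated)
Conditions: n-BuLi, THF, −20 to 0 °C; then I2, THF, −78 °C to rt
Reagents that add atoms: iodine, II
Why: Directed ortho-metalation is steered by the chelating MOM ether and the neighbouring methoxy group to one of the two equivalent free ring positions, and iodinolysis of the aryllithium puts iodine at the future C4a, next to the oxygen that becomes O1.

Step 5
Reactants: 10 4-hydroxybenzaldehyde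
Product: 11 4-(methoxymethoxy)benzaldehyde
Conditions: MOMCl, i-Pr2NEt, CH2Cl2, 0 °C to rt
Reagents that add atoms: chloromethyl methyl ether, COCCl
Why: Amine-mediated O-alkylation of a phenol (MOM protection) is routine and leaves the aldehyde untouched.

Step 6
Reactants: 11 4-(methoxymethoxy)benzaldehyde
Product: 12 1-(2-methoxyethenyl)-4-(methoxymethoxy)benzene (E/Z mixture, used as such)
Conditions: [Ph3PCH2OMe]Cl, t-BuOK, THF, 0 °C; then 11, 0 °C to rt
Reagents that add atoms: (methoxymethyl)triphenylphosphonium chloride, COC[P+](c1ccccc1)(c1ccccc1)c1ccccc1.[Cl-]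
Why: Wittig methoxymethylenation of an aromatic aldehyde is reliable, and a mixture of alkene isomers is acceptable because step 7 erases this geometry.

Step 7
Reactants: 12 1-(2-methoxyethenyl)-4-(methoxymethoxy)benzene
Product: 14 1-[(Z)-1-bromo-2-methoxyethenyl]-4-(methoxymethoxy)benzene, via dibromide 13 (not isolated)
Conditions: Br2 (1.0 equiv), CH2Cl2, −78 °C; then DBU, −78 °C to rt
Reagents that add atoms: bromine, BrBr
Why: Electrophilic bromine addition to the enol ether, which is far more nucleophilic than the arene, is followed by amine-induced dehydrobromination in which the labile bromide next to oxygen leaves and the acidic benzylic hydrogen is removed, so bromine stays on the aryl-bearing carbon and the aryl group ends up trans to methoxy.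

Step 8
Reactants: 14 1-[(Z)-1-bromo-2-methoxyethenyl]-4-(methoxymethoxy)benzene
Product: 16 2-[(E)-2-methoxy-1-[4-(methoxymethoxy)phenyl]ethenyl]-4,4,5,5-tetramethyl-1,3,2-dioxaborolane, via vinyllithium 15 (not isolated)
Conditions: t-BuLi (2 equiv), Et2O, −78 °C; then i-PrOBpin, −78 °C to rt; H2O
Reagents that add atoms: 2-isopropoxy-4,4,5,5-tetramethyl-1,3,2-dioxaborolane, CC(C)OB1OC(C)(C)C(C)(C)O1
Why: Bromine–lithium exchange with retention gives a vinyllithium whose lithium is cis to methoxy, hence chelated and unable to lose lithium methoxide by anti β-elimination at −78 °C, and electrophilic borylation with the isopropoxyboronate followed by loss of isopropoxide gives the pinacol boronate.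

Step 9
Reactants: 9 1-iodo-2,4-dimethoxy-6-(methoxymethoxy)-3-(3-methylbut-2-enyl)benzene; 16 2-[(E)-2-methoxy-1-[4-(methoxymethoxy)phenyl]ethenyl]-4,4,5,5-tetramethyl-1,3,2-dioxaborolane; 17 carbon monoxide
Product: 18 (Z)-1-[2,4-dimethoxy-6-(methoxymethoxy)-3-(3-methylbut-2-enyl)phenyl]-3-methoxy-2-[4-(methoxymethoxy)phenyl]prop-2-en-1-one
Conditions: 16 (1.5 equiv), CO (4 bar), PdCl2(IPr)(3-chloropyridine) (5 mol %; IPr = 1,3-bis(2,6-diisopropylphenyl)imidazol-2-ylidene), Cs2CO3 (3 equiv), chlorobenzene, 80 °C
Reagents that add atoms: none
Why: Zerovalent palladium, formed in the flask from the divalent precatalyst, inserts into the carbon–iodine bond of 9, CO undergoes migratory insertion to make C4–C4a in an aroylpalladium iodide, carbonate-assisted transmetalation transfers the alkenyl group of 16 with retention, and reductive elimination makes C3–C4. The closest known reaction type is the carbonylative Suzuki–Miyaura coupling of aryl iodides with alkenylboron reagents to aryl vinyl ketones, and carbene-ligated palladium catalysts of this kind are the established answer to aryl iodides with two ortho substituents. No ring is closed and no stereocentre is formed; only the alkene geometry is carried through, and it plays no part later. The selectivity needed is ketone formation over direct aryl–alkenyl coupling, and the substrate secures it because its two ortho alkoxy groups slow transmetalation at the arylpalladium stage while the crowded, electron-rich aryl group migrates to CO quickly, an order that the CO pressure reinforces. The prenyl alkene sits meta to the reacting carbon and cannot reach palladium for a Heck-type cyclisation, and the MOM ethers, methyl ethers and enol ether are inert to Cs2CO3. The excess of 16 covers losses by protodeboronation.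

Step 10
Reactants: 18 (Z)-1-[2,4-dimethoxy-6-(methoxymethoxy)-3-(3-methylbut-2-enyl)phenyl]-3-methoxy-2-[4-(methoxymethoxy)phenyl]prop-2-en-1-one
Product: 20 3-(4-hydroxyphenyl)-5,7-dimethoxy-6-(3-methylbut-2-enyl)chromen-4-one, via free bisphenol enone 19 (not isolated)
Conditions: HCl (1.25 M in MeOH), 40 °C
Reagents that add atoms: none
Why: Acid-catalysed transacetalisation removes both MOM groups, and the freed O1 phenol adds to C2 of the activated enone in a 6-endo oxa-Michael addition and expels methanol (addition–elimination), while the prenyl group, flanked only by methyl ethers, has no free phenol to cyclise onto.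

Step 11
Reactants: 20 3-(4-hydroxyphenyl)-5,7-dimethoxy-6-(3-methylbut-2-enyl)chromen-4-one
Product: 21 gancaonin G, 5-hydroxy-3-(4-hydroxyphenyl)-7-methoxy-6-(3-methylbut-2-enyl)chromen-4-one
Conditions: MgI2·OEt2 (3 equiv), THF, reflux; then H2O
Reagents that add atoms: none
Why: Magnesium chelated between the C4 carbonyl and the C5 oxygen activates only that methyl group for SN2 attack by iodide (chelation-assisted aryl methyl ether cleavage), which spares the C7 methyl ether and, as known for prenylated 5-methoxyflavonoids, is mild enough not to cyclise the prenyl group onto the new phenol.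

Compound list
1 | 3,5-dimethoxyphenol | COc1cc(O)cc(OC)c1 | starting material
2 | (3,5-dimethoxyphenoxy)triisopropylsilane | COc1cc(OC)cc(O[Si](C(C)C)(C(C)C)C(C)C)c1 | intermediate
3 | 1-bromo-3-methylbut-2-ene | CC(C)=CCBr | starting material
4 | [2,6-dimethoxy-4-(triisopropylsilyloxy)phenyl]lithium | [Li]c1c(OC)cc(O[Si](C(C)C)(C(C)C)C(C)C)cc1OC | intermediate
5 | [3,5-dimethoxy-4-(3-methylbut-2-enyl)phenoxy]triisopropylsilane | COc1cc(O[Si](C(C)C)(C(C)C)C(C)C)cc(OC)c1CC=C(C)C | intermediate
6 | tetrabutylammonium 3,5-dimethoxy-4-(3-methylbut-2-enyl)phenoxide | COc1cc([O-])cc(OC)c1CC=C(C)C.CCCC[N+](CCCC)(CCCC)CCCC | intermediate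
7 | 1,3-dimethoxy-5-(methoxymethoxy)-2-(3-methylbut-2-enyl)benzene | COCOc1cc(OC)c(CC=C(C)C)c(OC)c1 | intermediate
8 | [2,4-dimethoxy-6-(methoxymethoxy)-3-(3-methylbut-2-enyl)phenyl]lithium | COCOc1cc(OC)c(CC=C(C)C)c(OC)c1[Li] | intermediate
9 | 1-iodo-2,4-dimethoxy-6-(methoxymethoxy)-3-(3-methylbut-2-enyl)benzene | COCOc1cc(OC)c(CC=C(C)C)c(OC)c1I | intermediate
10 | 4-hydroxybenzaldehyde | O=Cc1ccc(O)cc1 | starting material
11 | 4-(methoxymethoxy)benzaldehyde | COCOc1ccc(C=O)cc1 | intermediate
12 | 1-(2-methoxyethenyl)-4-(methoxymethoxy)benzene, E/Z mixture | COC=Cc1ccc(OCOC)cc1 | intermediate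
13 | 1-(1,2-dibromo-2-methoxyethyl)-4-(methoxymethoxy)benzene, mixture of racemic diastereomers | COC(Br)C(Br)c1ccc(OCOC)cc1 | intermediate
14 | 1-[(Z)-1-bromo-2-methoxyethenyl]-4-(methoxymethoxy)benzene | CO/C=C(\Br)c1ccc(OCOC)cc1 | intermediate
15 | [(E)-2-methoxy-1-[4-(methoxymethoxy)phenyl]ethenyl]lithium (lithium cis to methoxy) | CO/C=C(\[Li])c1ccc(OCOC)cc1 | intermediate
16 | 2-[(E)-2-methoxy-1-[4-(methoxymethoxy)phenyl]ethenyl]-4,4,5,5-tetramethyl-1,3,2-dioxaborolane (boron cis to methoxy) | CO/C=C(\B1OC(C)(C)C(C)(C)O1)c1ccc(OCOC)cc1 | intermediate
17 | carbon monoxide | [C-]#[O+] | starting material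
18 | (Z)-1-[2,4-dimethoxy-6-(methoxymethoxy)-3-(3-methylbut-2-enyl)phenyl]-3-methoxy-2-[4-(methoxymethoxy)phenyl]prop-2-en-1-one | CO/C=C(\C(=O)c1c(OCOC)cc(OC)c(CC=C(C)C)c1OC)c1ccc(OCOC)cc1 | intermediate
19 | (Z)-1-[6-hydroxy-2,4-dimethoxy-3-(3-methylbut-2-enyl)phenyl]-2-(4-hydroxyphenyl)-3-methoxyprop-2-en-1-one | CO/C=C(\C(=O)c1c(O)cc(OC)c(CC=C(C)C)c1OC)c1ccc(O)cc1 | intermediate
20 | 3-(4-hydroxyphenyl)-5,7-dimethoxy-6-(3-methylbut-2-enyl)chromen-4-one | COc1cc2occ(-c3ccc(O)cc3)c(=O)c2c(OC)c1CC=C(C)C | intermediate
21 | gancaonin G, 5-hydroxy-3-(4-hydroxyphenyl)-7-methoxy-6-(3-methylbut-2-enyl)chromen-4-one | COc1cc2occ(-c3ccc(O)cc3)c(=O)c2c(O)c1CC=C(C)C | target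

Total step count: 11.
Longest linear sequence: 7 steps (steps 1–4, then 9–11). The ring B branch, steps 5–8, is equally long.

Steps most likely to fail

Risk 1, step 9. Transmetalation may stall at the crowded aroylpalladium stage. Direct coupling without CO uptake or protodeboronation of the electron-rich alkenylboronate could then take over. The fallback takes C4 from a formyl group instead of CO and sets out from 7 and 14. Aryllithium 8, made from 7 as in step 4, is quenched with DMF to give 2,4-dimethoxy-6-(methoxymethoxy)-3-(3-methylbut-2-enyl)benzaldehyde F1. Vinyllithium 15, made from 14 as in step 8, adds to this aldehyde at −78 °C to give racemic (Z)-1-[2,4-dimethoxy-6-(methoxymethoxy)-3-(3-methylbut-2-enyl)phenyl]-3-methoxy-2-[4-(methoxymethoxy)phenyl]prop-2-en-1-ol F2. This acid-sensitive alcohol is oxidised without delay under neutral conditions with MnO2 in CH2Cl2. The fallback rejoins the route at 18.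

Risk 2, step 8. The vinyllithium may lose lithium methoxide by β-elimination. The bromide may also undergo dehydrobromination by the alkyllithium, or ring lithiation next to the MOM ether. The fallback avoids organolithium chemistry. It sets out from 14 and uses a Miyaura borylation (B2pin2, PdCl2(PPh3)2, PPh3, KOPh, toluene, 50 °C), which proceeds with retention of alkene geometry and rejoins the route at 16. No compound outside the list is made (F0).

Risk 3, step 4. Deprotonation of the doubly activated benzylic and allylic methylene group of the prenyl chain may compete with ring metalation and erode the regiocontrol of the iodination. The fallback replaces metalation by electrophilic aromatic substitution. It sets out from 7, which is treated with N-iodosuccinimide (1.0 equiv) in MeCN at 0 °C in the dark. The two free ring positions are equivalent, and three oxygen substituents activate them enough that the ring should outrun the alkene. The fallback rejoins the route at 9, and no compound outside the list is made (F0).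

Further compounds
F1 | step 9 | 2,4-dimethoxy-6-(methoxymethoxy)-3-(3-methylbut-2-enyl)benzaldehyde | COCOc1cc(OC)c(CC=C(C)C)c(OC)c1C=O
F2 | step 9 | (Z)-1-[2,4-dimethoxy-6-(methoxymethoxy)-3-(3-methylbut-2-enyl)phenyl]-3-methoxy-2-[4-(methoxymethoxy)phenyl]prop-2-en-1-ol, racemic | CO/C=C(\C(O)c1c(OCOC)cc(OC)c(CC=C(C)C)c1OC)c1ccc(OCOC)cc1
F0 | step 8 | none | none
F0 | step 4 | none | none
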